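**Slowness first.** The north-east run slowed early: X, with D counted in it, gained a fraction 0.0450 /h of the charge between 3.00 h and 5.00 h, then a smaller 0.0300 /h up to 8.00 h.

- north-east: E 0.32 M; Z 55 mM (held); run made earlier
- flask: E 0.16 M; Z 55 mM (held); time 40 h

north-east run (percent of the E charged)

| time / h | X / % | D / % |
|---|---|---|
| 1.00 | 4 | 0 |
| 3.00 | 20 | 1 |
| 5.00 | 29 | 11 |
| 8.00 | 38 | 20 |

(readings scatter by 1.5 percentage points)

- amounts and yields of X count D too
- given per volume of solution although it is solid: D
- at the start none of Z is in solution
- G is what Z becomes in solution

- how much X and D together there is at 40 h, in percent of the E charged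
- concentration of G in solution at 40 h, in percent of saturation

**Counting turnovers.** Those paces stood 2.50 h apart, so I read one halving every 4.27 h, a loose reading under the scatter. Assuming that pace, this flask's 40 h held 9.36 halvings. I therefore reckoned it finished, with G near saturation.

**The bracket.** A straight line of pace against X, through those two stretches and extended beyond them, pointed to zero pace at 51.5% for the north-east run, again a reading under the scatter. I took the remaining E as lost another way, giving B = 1.06, the E made into X per E lost otherwise, a selectivity factor. The charge caps this flask at 100%. If the loss scaled with charge as the step to X does, B would hold and give 51.5% as the lower end of my bracket. A loss by pairs of E would double B at half the charge, to 2.12, and I committed to 68.0%.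

**The result.** The forecast gave 33% (27% to 43%) and 99% (93% to 100%), expecting “probably little or no D forms”, which put its yield below my bracket. The flask gave 75.7% and >99.9%.

    E + G → X (k = 4.70 /M/h)
    2 E → Q (k = 0.280 /M/h)
    Z ⇌ G, rate k3*(csat - [G]) (kL = 0.760 /h)
    D ⇌ X, rate k4*(cs4 - [X]) while solid is left; crystals form when [X] > cs4 (solubility = 0.0580 M, k = 5.40 /h)

That yield lies above my figure, with 0.0061% of E left. Its B was 3.12, against my 2.12.

**Second flask.** At 0.096 M of E, scaling that B by charge gives 5.20, hence 83.9%. The computed flask gave 84.7%.

The readings are simulated with constants of no real substance, noise included.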